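Oxolane numbering: O1, C2 (aryl), C3 (CH2OH), C4 (aroyl), C5. Everything rests on cutting the ketone carbon from C4. The feature exploited is that C5, C4, C3 and the hydroxymethyl carbon are the four carbons of a butenolide with C4 as β-carbon, while the ketone carbon is an umpoled aldehyde carbon, and that both aryl rings are identical. The precursors are a lithiated aryl dithiane, a chiral 5-menthyloxybutenolide and the parent aldehyde. In one operation the dithiane anion adds to C4 and the enolate captures the aldehyde, which makes the key bond, brings in both aryl units and fixes C3 absolutely. Reduction, stereoconvergent ring closure, unmasking and C4 epimerization finish.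

Key step: step 2

Remark: butenolide 3 is taken as purchasable (otherwise one operation from 5-hydroxyfuran-2(5H)-one and (−)-menthol). The carbinol carbon made in step 2 is not controlled, so 6 and 7 are written without configuration at that atom and both epimers are carried on together.

Step 1
Reactants: 1 3-(benzyloxy)-4-methoxybenzaldehyde
Product: 2 2-[3-(benzyloxy)-4-methoxyphenyl]-1,3-dithiane
Conditions: HS(CH2)3SH, BF3·OEt2 (cat.), CH2Cl2, 0 °C → rt
Reagents that add atoms: propane-1,3-dithiol, SCCCS
Why: Lewis-acid-catalysed dithioacetalization of the aromatic aldehyde turns the formyl carbon into a latent acyl anion, and the benzyl ether is stable to catalytic BF3·OEt2 at this temperature.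

Step 2
Reactants: 2 2-[3-(benzyloxy)-4-methoxyphenyl]-1,3-dithiane; 3 (5R)-5-{[(1R,2S,5R)-5-methyl-2-(propan-2-yl)cyclohexyl]oxy}furan-2(5H)-one; 1 3-(benzyloxy)-4-methoxybenzaldehyde
Product: 6 (3S,4R,5R)-3-{[3-(benzyloxy)-4-methoxyphenyl](hydroxy)methyl}-4-{2-[3-(benzyloxy)-4-methoxyphenyl]-1,3-dithian-2-yl}-5-{[(1R,2S,5R)-5-methyl-2-(propan-2-yl)cyclohexyl]oxy}oxolan-2-one, via 2-aryl-2-lithio-1,3-dithiane 4 (not isolated), via lactone lithium enolate 5 (not isolated)
Conditions: n-BuLi, THF, −78 → −20 °C; 3, −78 °C; then 1, −78 °C; AcOH quench at −78 °C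
Reagents that add atoms: none
Why: The sulfur-stabilized carbanion 4 (Corey–Seebach acyl anion equivalent of the aroyl group) adds in Michael fashion to the β-carbon of butenolide 3, which forms the bond between the future ketone carbon and the future C4 of the oxolane and gives enolate 5; 5 then adds to the carbonyl group of a second molecule of 1 in an aldol reaction. The closest known reaction type is the tandem conjugate addition–aldol (or alkylation) of 2-aryl-2-lithio-1,3-dithianes with 5-alkoxyfuran-2(5H)-ones, a standard entry to lignan skeletons. No ring is closed in this step. The new centre at lactone C4 is controlled by the acetal centre C5, the nucleophile entering anti to the menthyloxy group, and the new centre at lactone C3 is controlled by C4, the aldehyde entering anti to the bulky dithianyl group, so the lactone should be 4,5-trans-3,4-trans; the carbinol centre is not controlled and need not be, because it is ionized in step 4. The step needs 1,4- over 1,2-addition, which the soft, hindered, doubly sulfur-stabilized anion and the unsaturated lactone secure, and it needs capture of the enolate before proton transfer, which is secured because neither 3 nor 1 carries an acidic C–H and the cold acidic quench prevents retro-aldol.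

Step 3
Reactants: 6 (3S,4R,5R)-aldol lactone
Product: 7 (2R,3R)-2-{2-[3-(benzyloxy)-4-methoxyphenyl]-1,3-dithian-2-yl}-3-{[3-(benzyloxy)-4-methoxyphenyl](hydroxy)methyl}butane-1,4-diol
Conditions: LiAlH4, THF, 0 °C → rt; H2O/aq. NaOH work-up
Reagents that add atoms: none
Why: Hydride reduction of the alkoxy lactone gives a lactol alkoxide that opens, the hemiacetal so freed expels mentholate, and both aldehydes are reduced, so the acylal becomes a 1,4-diol with release of the auxiliary, while the dithiane, the benzyl ethers and the two backbone stereocentres are untouched.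

Step 4
Reactants: 7 (2R,3R)-dithianyl triol
Product: 8 [(2S,3R,4R)-2-[3-(benzyloxy)-4-methoxyphenyl]-4-{2-[3-(benzyloxy)-4-methoxyphenyl]-1,3-dithian-2-yl}oxolan-3-yl]methanol
Conditions: CSA (10 mol %), CH2Cl2, 0 °C → rt
Reagents that add atoms: none
Why: Acid-catalysed SN1 cycloetherification in which either carbinol epimer ionizes to the same para-methoxy-stabilized benzylic cation, which is captured in a 5-exo mode by the primary hydroxyl on the dithiane-bearing branch (the other hydroxyl could only close an oxetane), the aryl group settling trans to the neighbouring CH2OH-bearing carbon in the less crowded transition state, which is also the more stable product should the closure reverse.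

Step 5
Reactants: 8 (2S,3R,4R)-dithianyl oxolane
Product: 9 [3-(benzyloxy)-4-methoxyphenyl][(3R,4R,5S)-5-[3-(benzyloxy)-4-methoxyphenyl]-4-(hydroxymethyl)oxolan-3-yl]methanone (3,4-cis; may sit in equilibrium with its bicyclic hemiketal)
Conditions: PhI(OCOCF3)2, MeCN/H2O 9:1, 0 °C
Reagents that add atoms: water, O
Why: Oxidative dethioketalization with iodine(III), in which sulfur is activated, the C–S bonds are cleaved through a thionium ion and water delivers the carbonyl oxygen, under conditions that should tolerate the free primary alcohol, the benzyl ethers and the cyclic benzylic ether during the short reaction time; no stereocentre is touched.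

Step 6
Reactants: 9 3,4-cis ketone
Product: 10 [3-(benzyloxy)-4-methoxyphenyl][(3S,4R,5S)-5-[3-(benzyloxy)-4-methoxyphenyl]-4-(hydroxymethyl)oxolan-3-yl]methanone
Conditions: DBU (0.3 equiv), CH2Cl2, rt
Reagents that add atoms: none
Why: Base-catalysed enolization (thermodynamic epimerization) at the only enolizable stereocentre, C4, should move the aroyl group trans to the C3 CH2OH group and so give the all-trans isomer, which is favoured because the 3,4-cis interaction is relieved, while C2 and C3 are not acidic and keep their configuration.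

Step 7
Reactants: 10 all-trans dibenzyl ketone
Product: 11 (3-hydroxy-4-methoxyphenyl)[(3S,4R,5S)-5-(3-hydroxy-4-methoxyphenyl)-4-(hydroxymethyl)oxolan-3-yl]methanone
Conditions: H2 (1 atm), 10% Pd/C, EtOAc, rt
Reagents that add atoms: none
Why: Heterogeneous hydrogenolysis of the two aryl benzyl ethers is fast at 1 atm in neutral ethyl acetate, conditions under which the electron-rich aryl ketone and the cyclic benzylic ether are expected to survive, and no stereocentre is touched.

Compound list
1 | 3-(benzyloxy)-4-methoxybenzaldehyde | COc1ccc(C=O)cc1OCc1ccccc1 | starting material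
2 | 2-[3-(benzyloxy)-4-methoxyphenyl]-1,3-dithiane | COc1ccc(C2SCCCS2)cc1OCc1ccccc1 | intermediate
3 | (5R)-5-{[(1R,2S,5R)-5-methyl-2-(propan-2-yl)cyclohexyl]oxy}furan-2(5H)-one | O=C1C=C[C@H](O[C@@H]2C[C@H](C)CC[C@H]2C(C)C)O1 | starting material
4 | 2-[3-(benzyloxy)-4-methoxyphenyl]-2-lithio-1,3-dithiane | COc1ccc(C2([Li])SCCCS2)cc1OCc1ccccc1 | intermediate
5 | lithium enolate of (4R,5R)-4-{2-[3-(benzyloxy)-4-methoxyphenyl]-1,3-dithian-2-yl}-5-(menthyloxy)oxolan-2-one | [Li]OC1=C[C@@H](C2(c3ccc(OC)c(OCc4ccccc4)c3)SCCCS2)[C@H](O[C@@H]2C[C@H](C)CC[C@H]2C(C)C)O1 | intermediate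
6 | (3S,4R,5R)-3-{[3-(benzyloxy)-4-methoxyphenyl](hydroxy)methyl}-4-{2-[3-(benzyloxy)-4-methoxyphenyl]-1,3-dithian-2-yl}-5-{[(1R,2S,5R)-5-methyl-2-(propan-2-yl)cyclohexyl]oxy}oxolan-2-one | O=C1O[C@@H](O[C@@H]2C[C@H](C)CC[C@H]2C(C)C)[C@H](C2(c3ccc(OC)c(OCc4ccccc4)c3)SCCCS2)[C@H]1C(O)c1ccc(OC)c(OCc2ccccc2)c1 | intermediate
7 | (2R,3R)-2-{2-[3-(benzyloxy)-4-methoxyphenyl]-1,3-dithian-2-yl}-3-{[3-(benzyloxy)-4-methoxyphenyl](hydroxy)methyl}butane-1,4-diol | OC[C@H](C1(c2ccc(OC)c(OCc3ccccc3)c2)SCCCS1)[C@H](CO)C(O)c1ccc(OC)c(OCc2ccccc2)c1 | intermediate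
8 | [(2S,3R,4R)-2-[3-(benzyloxy)-4-methoxyphenyl]-4-{2-[3-(benzyloxy)-4-methoxyphenyl]-1,3-dithian-2-yl}oxolan-3-yl]methanol | COc1ccc(C2(SCCCS2)[C@H]2CO[C@H](c3ccc(OC)c(OCc4ccccc4)c3)[C@H]2CO)cc1OCc1ccccc1 | intermediate
9 | [3-(benzyloxy)-4-methoxyphenyl][(3R,4R,5S)-5-[3-(benzyloxy)-4-methoxyphenyl]-4-(hydroxymethyl)oxolan-3-yl]methanone | COc1ccc(C(=O)[C@H]2CO[C@H](c3ccc(OC)c(OCc4ccccc4)c3)[C@H]2CO)cc1OCc1ccccc1 | intermediate
10 | [3-(benzyloxy)-4-methoxyphenyl][(3S,4R,5S)-5-[3-(benzyloxy)-4-methoxyphenyl]-4-(hydroxymethyl)oxolan-3-yl]methanone | COc1ccc(C(=O)[C@@H]2CO[C@H](c3ccc(OC)c(OCc4ccccc4)c3)[C@H]2CO)cc1OCc1ccccc1 | intermediate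
11 | (3-hydroxy-4-methoxyphenyl)[(3S,4R,5S)-5-(3-hydroxy-4-methoxyphenyl)-4-(hydroxymethyl)oxolan-3-yl]methanone | COc1ccc(C(=O)[C@@H]2CO[C@H](c3ccc(OC)c(O)c3)[C@H]2CO)cc1O | target

Total step count: 7
Longest linear sequence: 7 steps (1 → 2 → 6 → 7 → 8 → 9 → 10 → 11)

Steps most likely to fail

Step 2. The aldol capture of enolate 5 may be incomplete or may revert during the quench (retro-aldol), or part of the carbanion may attack the lactone carbonyl. The fallback separates the two bond formations; it sets out from 2 and 3 and comes back at 6. The Michael addition alone is run and quenched with NH4Cl at −78 °C to give (4R,5R)-4-{2-[3-(benzyloxy)-4-methoxyphenyl]-1,3-dithian-2-yl}-5-(menthyloxy)oxolan-2-one F1, which already holds the key bond. F1 is then enolized with LDA in THF at −78 °C, transmetalated with ZnCl2 and treated with 1, the zinc aldolate being less prone to retro-aldol, to give 6.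

Step 4. Capture of the benzylic cation by the electron-rich aryl ring on the dithiane carbon (Friedel–Crafts closure to an aryltetralin) may compete with capture by oxygen, and prolonged acid may erode the selectivity at C2. The fallback sets out from 6 and comes back at 9.
- The dithiane is removed at the lactone stage with PhI(OCOCF3)2 in aqueous MeCN to give (3S,4R,5R)-4-[3-(benzyloxy)-4-methoxybenzoyl]-3-{[3-(benzyloxy)-4-methoxyphenyl](hydroxy)methyl}-5-(menthyloxy)oxolan-2-one F2.
- LiAlH4 in THF reduces lactone, acylal and ketone to the C2-symmetric (2R,3R)-2,3-bis{[3-(benzyloxy)-4-methoxyphenyl](hydroxy)methyl}butane-1,4-diol F3.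
- Catalytic CSA in CH2Cl2 closes both benzylic carbinols onto the primary hydroxyls to give the cis-fused di-exo (1S,3aR,4S,6aR)-1,4-bis[3-(benzyloxy)-4-methoxyphenyl]tetrahydro-1H,3H-furo[3,4-c]furan F4.
- One equivalent of DDQ in wet CH2Cl2 at 0 °C oxidizes one benzylic ether C–H (the two are homotopic, so either gives the same product), and the hemiketal opens to 9, which is epimerized as in step 6.

Step 6. The equilibration may stop at a mixture because the cis isomer is held as its bicyclic hemiketal or by an OH···O=C hydrogen bond, and stronger base may open the ring by β-elimination of O1. The fallback sets out from 9 and comes back at 10. The primary hydroxyl is blocked first (TBSCl, imidazole, DMF) to give [3-(benzyloxy)-4-methoxyphenyl][(3R,4R,5S)-5-[3-(benzyloxy)-4-methoxyphenyl]-4-{[(tert-butyldimethylsilyl)oxy]methyl}oxolan-3-yl]methanone F5, in which no hemiketal can form and the cis-3,4 strain is larger. DBU in toluene at 60 °C should then give the all-trans [3-(benzyloxy)-4-methoxyphenyl][(3S,4R,5S)-5-[3-(benzyloxy)-4-methoxyphenyl]-4-{[(tert-butyldimethylsilyl)oxy]methyl}oxolan-3-yl]methanone F6, and TBAF buffered with AcOH in THF returns 10.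

Further compounds
F1 | step 2 | (4R,5R)-4-{2-[3-(benzyloxy)-4-methoxyphenyl]-1,3-dithian-2-yl}-5-{[(1R,2S,5R)-5-methyl-2-(propan-2-yl)cyclohexyl]oxy}oxolan-2-one | O=C1C[C@@H](C2(c3ccc(OC)c(OCc4ccccc4)c3)SCCCS2)[C@H](O[C@@H]2C[C@H](C)CC[C@H]2C(C)C)O1
F2 | step 4 | (3S,4R,5R)-4-[3-(benzyloxy)-4-methoxybenzoyl]-3-{[3-(benzyloxy)-4-methoxyphenyl](hydroxy)methyl}-5-{[(1R,2S,5R)-5-methyl-2-(propan-2-yl)cyclohexyl]oxy}oxolan-2-one | O=C1O[C@@H](O[C@@H]2C[C@H](C)CC[C@H]2C(C)C)[C@H](C(=O)c2ccc(OC)c(OCc3ccccc3)c2)[C@H]1C(O)c1ccc(OC)c(OCc2ccccc2)c1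
F3 | step 4 | (2R,3R)-2,3-bis{[3-(benzyloxy)-4-methoxyphenyl](hydroxy)methyl}butane-1,4-diol | OC[C@H](C(O)c1ccc(OC)c(OCc2ccccc2)c1)[C@H](CO)C(O)c1ccc(OC)c(OCc2ccccc2)c1
F4 | step 4 | (1S,3aR,4S,6aR)-1,4-bis[3-(benzyloxy)-4-methoxyphenyl]tetrahydro-1H,3H-furo[3,4-c]furan | COc1ccc([C@H]2OC[C@H]3[C@@H]2CO[C@@H]3c2ccc(OC)c(OCc3ccccc3)c2)cc1OCc1ccccc1
F5 | step 6 | [3-(benzyloxy)-4-methoxyphenyl][(3R,4R,5S)-5-[3-(benzyloxy)-4-methoxyphenyl]-4-{[(tert-butyldimethylsilyl)oxy]methyl}oxolan-3-yl]methanone | COc1ccc(C(=O)[C@H]2CO[C@H](c3ccc(OC)c(OCc4ccccc4)c3)[C@H]2CO[Si](C)(C)C(C)(C)C)cc1OCc1ccccc1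
F6 | step 6 | [3-(benzyloxy)-4-methoxyphenyl][(3S,4R,5S)-5-[3-(benzyloxy)-4-methoxyphenyl]-4-{[(tert-butyldimethylsilyl)oxy]methyl}oxolan-3-yl]methanone | COc1ccc(C(=O)[C@@H]2CO[C@H](c3ccc(OC)c(OCc4ccccc4)c3)[C@H]2CO[Si](C)(C)C(C)(C)C)cc1OCc1ccccc1
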